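**Retrosynthetic overview**
1. Esters last: the C1 angelate by acylation; the C3 tiglate and the C1 carbinol together by an Evans–Tishchenko reaction of a β-hydroxy ketone; the C3 oxygen by asymmetric conjugate borylation of a ring-B enone.
2. Ring B (seven-membered): aldol condensation between an acetyl arm and a formyl arm that stand on the two one-carbon bridges of a bicyclo[3.1.1]heptenone.
3. Cyclobutane and ring A in one event: ring expansion of a cyclopentenone by a tethered diazoalkane (1,2-shift of the quaternary ring carbon onto the diazo carbon).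
4. Cyclopentenone: aldol condensation of a 1,4-diketone, which comes from an asymmetric Michael addition of a cyano ketone to an ene-dicarbonyl acceptor made by cross-aldol condensation.
5. Ring order: five-membered enone, then six-membered enone ring A plus cyclobutane (one step), then ring B.

Assumption: atom labels C1 to C11 follow the ring atoms of the target SMILES in the order written (C1 bears the angelate, C3 the tiglate, C4 the gem-dimethyl group, C5/C6/C10/C11 form the cyclobutane, C7 is the ring ketone, C9 bears the vinylic methyl); compounds 1 and 4 are taken as purchasable.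

Step 1
Reactants: 1 3,3-dimethylpent-4-enal; 2 2-oxopropanal (methylglyoxal, 40% aq.)
Product: 3 (2Z)-2-(2-methylbut-3-en-2-yl)-4-oxopent-2-enal
Conditions: pyrrolidine (20 mol%), EtCO2H (20 mol%), i-PrOH, 45 °C
Reagents that add atoms: none
Why: Amine-catalysed cross-aldol condensation in which the enamine of 1 (its only enolisable carbon, C5) attacks the aldehyde carbon of 2 (C10) and water is lost; the alkene geometry is erased in step 2.

Step 2
Reactants: 4 2-methyl-3-oxobutanenitrile; 3 (2Z)-2-(2-methylbut-3-en-2-yl)-4-oxopent-2-enal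
Product: 5 (2S,3S,4R)-2,3-diacetyl-4-formyl-2,5,5-trimethylhept-6-enenitrile
Conditions: 9-O-benzylcupreidine or 9-O-benzylcupreine (10 mol%, whichever pseudoenantiomer furnishes 5), CH2Cl2, −20 °C
Reagents that add atoms: none
Why: Cinchona-base-catalysed asymmetric Michael addition with catalyst-directed protonation (tandem conjugate addition–protonation): the cyano ketone adds to C10 (β to the formyl group; the other alkene carbon is shielded by the tert-alkyl group), the catalyst sets the quaternary centre C11 and delivers the proton to C5, and C10 stays epimerisable and is corrected in step 3.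

Step 3
Reactants: 5 (2S,3S,4R)-2,3-diacetyl-4-formyl-2,5,5-trimethylhept-6-enenitrile
Product: 7 (1S,2R)-2-{(1E,2R)-3,3-dimethyl-1-[2-(4-methylbenzenesulfonyl)hydrazinylidene]pent-4-en-2-yl}-1,3-dimethyl-5-oxocyclopent-3-ene-1-carbonitrile, via tosylhydrazone 6 (not isolated)
Conditions: TsNHNH2, MeOH, 0 °C; evaporate; DBU, MeCN, 40 °C
Reagents that add atoms: 4-methylbenzenesulfonohydrazide, Cc1ccc(cc1)S(=O)(=O)NN
Why: Chemoselective hydrazone formation at the aldehyde followed by intramolecular aldol condensation of the 1,4-diketone (the methyl of the hindered acetyl on C11 attacks the less hindered acetyl on C10) gives the 3-methylcyclopentenone; DBU equilibrates C10 (γ-H of the enone) so that the side chain is trans to the C11 methyl and cis to the small cyano group.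

Step 4
Reactants: 7 (1S,2R)-2-{(1E,2R)-3,3-dimethyl-1-[2-(4-methylbenzenesulfonyl)hydrazinylidene]pent-4-en-2-yl}-1,3-dimethyl-5-oxocyclopent-3-ene-1-carbonitrile
Product: 10 (1R,5R,6R,7S)-2,6-dimethyl-7-(2-methylbut-3-en-2-yl)-4-oxobicyclo[3.1.1]hept-2-ene-6-carbonitrile, via diazoalkane 8 (not isolated), via diazonium alkoxide 9 (not isolated)
Conditions: NaH, THF, 0 °C; then LiOTf, BnEt3NCl (10 mol%), 1,4-dioxane, 45 °C
Reagents that add atoms: none
Why: Proposed new method: an intramolecular Tiffeneau–Demjanov-type ring expansion in which the non-stabilised diazoalkane 8 (Bamford–Stevens generation) adds through its carbon C6 to the lithium-activated ring carbonyl C7 (the only five-membered closure available), giving the bicyclo[2.2.1] diazonium alkoxide 9; there the exo tert-alkyl group on C5 forces N2+ endo, antiperiplanar to the C7–C11 bond, so the apical quaternary carbon C11 (not the vinyl carbon C8) makes the 1,2-shift as N2 leaves, with inversion at C6 (which sets C6) and retention at C11, expanding the five-membered enone to the six-membered enone and closing the cyclobutane at once, the small cyano group taking the crowded position that faces the C5 substituent; the closest known reactions are the Lewis-acid-promoted intermolecular ring expansion of cycloalkanones with diazoalkanes and the semipinacol shift of 2-norbornyl systems, and the intramolecular, bridged, cyclobutane-forming version is new.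

Step 5
Reactants: 10 (1R,5R,6R,7S)-2,6-dimethyl-7-(2-methylbut-3-en-2-yl)-4-oxobicyclo[3.1.1]hept-2-ene-6-carbonitrile
Product: 13 (1R,5R,6R,7S)-6-acetyl-4,6-dimethyl-7-(2-methylbut-3-en-2-yl)bicyclo[3.1.1]hept-3-en-2-one, via lithium dienolate 11 (not isolated), via lithium ketimide 12 (not isolated)
Conditions: LiN(i-Pr)2 (1.1 equiv), THF, −78 °C; MeLi (3 equiv), −78 to 0 °C; 2 M HCl, rt
Reagents that add atoms: methyllithium, [Li]C; water, O
Why: Enolate protection followed by organolithium addition to a nitrile: γ-deprotonation (C6 is a bridgehead, so only the C9 methyl is acidic) masks the ring ketone as its dienolate, MeLi adds once to the nitrile, and acid hydrolyses the ketimine and restores the conjugated enone without touching a stereocentre.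

Step 6
Reactants: 13 (1R,5R,6R,7S)-6-acetyl-4,6-dimethyl-7-(2-methylbut-3-en-2-yl)bicyclo[3.1.1]hept-3-en-2-one
Product: 14 2-[(1R,5R,6R,7S)-6-acetyl-4,6-dimethyl-2-oxobicyclo[3.1.1]hept-3-en-7-yl]-2-methylpropanal
Conditions: OsO4 (2 mol%), NaIO4 (4 equiv), 2,6-lutidine, 1,4-dioxane/H2O 3:1, rt
Reagents that add atoms: osmium tetroxide (oxygen donor, reoxidised by NaIO4), O=[Os](=O)(=O)=O; sodium periodate, [Na+].[O-]I(=O)(=O)=O
Why: Lemieux–Johnson oxidative cleavage, in which OsO4 dihydroxylates the electron-richer monosubstituted alkene much faster than the electron-poor trisubstituted enone alkene and periodate cleaves the diol to the non-enolisable aldehyde (C3).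

Step 7
Reactants: 14 2-[(1R,5R,6R,7S)-6-acetyl-4,6-dimethyl-2-oxobicyclo[3.1.1]hept-3-en-7-yl]-2-methylpropanal
Product: 15 (1R,2R,7S,8R)-2,6,6,9-tetramethyltricyclo[5.4.0.0^{2,8}]undeca-4,9-diene-3,11-dione
Conditions: KOH, MeOH, 40 °C
Reagents that add atoms: none
Why: Intramolecular aldol condensation with a single possible enolate (the acetyl CH3, since C11 is quaternary) and a non-enolisable aldehyde; the two arms stand face to face on the anti positions of the cyclobutane, so ring B closes and relieves their 1,3-repulsion.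

Step 8
Reactants: 15 (1R,2R,7S,8R)-2,6,6,9-tetramethyltricyclo[5.4.0.0^{2,8}]undeca-4,9-diene-3,11-dione
Product: 17 (1R,2R,5R,7S,8R)-5-hydroxy-2,6,6,9-tetramethyltricyclo[5.4.0.0^{2,8}]undec-9-ene-3,11-dione, via boronate 16 (not isolated)
Conditions: CuCl (5 mol%), (R)-DTBM-SEGPHOS (6 mol%), NaOtBu (10 mol%), B2pin2 (1.1 equiv), MeOH (2 equiv), THF, 0 °C; then NaBO3·4H2O, THF/H2O, rt
Reagents that add atoms: bis(pinacolato)diboron, CC1(C)OB(OC1(C)C)B1OC(C)(C)C(C)(C)O1; sodium perborate tetrahydrate, [Na+].[Na+].O[B-]1(O)OO[B-](O)(O)OO1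
Why: Copper-catalysed asymmetric conjugate borylation, in which the borylcopper adds to the β-monosubstituted ring-B enone rather than the slower β,β-disubstituted ring-A enone; the cage gives almost no facial bias, so the ligand enantiomer is picked to give the (5R)-boronate and thereby sets C3, and perborate oxidation goes with retention.

Step 9
Reactants: 17 (1R,2R,5R,7S,8R)-5-hydroxy-2,6,6,9-tetramethyltricyclo[5.4.0.0^{2,8}]undec-9-ene-3,11-dione; 18 (2E)-2-methylbut-2-enal (tiglic aldehyde)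
Product: 20 (1R,2R,3R,5R,7S,8R)-3-hydroxy-2,6,6,9-tetramethyl-11-oxotricyclo[5.4.0.0^{2,8}]undec-9-en-5-yl (2E)-2-methylbut-2-enoate, via hemiacetal 19 (not isolated)
Conditions: SmI2 (0.3 equiv), 18 (5 equiv), THF, −10 °C
Reagents that add atoms: none
Why: Evans–Tishchenko reduction, in which the samarium-bound hemiacetal 19 delivers its hydride intramolecularly to the C1 ketone from the face of the C3 oxygen, giving the 1,3-anti relationship (sets C1) and leaving the tiglate on the C3 oxygen in the same step.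

Step 10
Reactants: 20 (1R,2R,3R,5R,7S,8R)-3-hydroxy-2,6,6,9-tetramethyl-11-oxotricyclo[5.4.0.0^{2,8}]undec-9-en-5-yl (2E)-2-methylbut-2-enoate; 21 (2Z)-2-methylbut-2-enoic acid (angelic acid)
Product: 22 (1R,2R,3R,5R,7S,8R)-2,6,6,9-tetramethyl-3-{[(2Z)-2-methylbut-2-enoyl]oxy}-11-oxotricyclo[5.4.0.0^{2,8}]undec-9-en-5-yl (2E)-2-methylbut-2-enoate
Conditions: 21, 2,4,6-Cl3C6H2COCl, Et3N, PhMe, rt; then 20, PhMe, 80 °C
Reagents that add atoms: none
Why: Yamaguchi-type esterification through the mixed anhydride, run without a nucleophilic amine catalyst so that the Z double bond of the angelate does not isomerise; the only free hydroxyl (C1) is acylated and the product is the target.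

**Compound list**
1 | 3,3-dimethylpent-4-enal | C=CC(C)(C)CC=O | starting material
2 | 2-oxopropanal (methylglyoxal) | CC(=O)C=O | starting material
3 | (2Z)-2-(2-methylbut-3-en-2-yl)-4-oxopent-2-enal | C=CC(C)(C)/C(C=O)=C/C(C)=O | intermediate
4 | 2-methyl-3-oxobutanenitrile | CC(=O)C(C)C#N | starting material
5 | (2S,3S,4R)-2,3-diacetyl-4-formyl-2,5,5-trimethylhept-6-enenitrile | C=CC(C)(C)[C@H](C=O)[C@H](C(C)=O)[C@](C#N)(C)C(C)=O | intermediate
6 | N'-[(1E,2R,3S,4S)-3,4-diacetyl-4-cyano-2-(2-methylbut-3-en-2-yl)pentylidene]-4-methylbenzenesulfonohydrazide | C=CC(C)(C)[C@H](/C=N/NS(=O)(=O)c1ccc(C)cc1)[C@H](C(C)=O)[C@](C#N)(C)C(C)=O | intermediate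
7 | (1S,2R)-2-{(1E,2R)-3,3-dimethyl-1-[2-(4-methylbenzenesulfonyl)hydrazinylidene]pent-4-en-2-yl}-1,3-dimethyl-5-oxocyclopent-3-ene-1-carbonitrile | C=CC(C)(C)[C@H](/C=N/NS(=O)(=O)c1ccc(C)cc1)[C@@H]2C(C)=CC(=O)[C@@]2(C#N)C | intermediate
8 | (1S,2R)-2-[(2R)-1-diazo-3,3-dimethylpent-4-en-2-yl]-1,3-dimethyl-5-oxocyclopent-3-ene-1-carbonitrile | C=CC(C)(C)[C@H](C=[N+]=[N-])[C@@H]1C(C)=CC(=O)[C@@]1(C#N)C | intermediate
9 | zwitterionic 7-cyano-6-endo-diazonio-3,7-dimethyl-5-exo-(2-methylbut-3-en-2-yl)bicyclo[2.2.1]hept-2-en-1-olate (cyano group syn to the C5–C6 bridge) | C=CC(C)(C)[C@@H]1[C@@H]([N+]#N)[C@@]2([O-])C=C(C)[C@@H]1[C@]2(C#N)C | intermediate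
10 | (1R,5R,6R,7S)-2,6-dimethyl-7-(2-methylbut-3-en-2-yl)-4-oxobicyclo[3.1.1]hept-2-ene-6-carbonitrile | C=CC(C)(C)[C@@H]1[C@H]2C(=O)C=C(C)[C@@H]1[C@]2(C#N)C | intermediate
11 | lithium (1R,5R,6R,7S)-6-cyano-6-methyl-4-methylidene-7-(2-methylbut-3-en-2-yl)bicyclo[3.1.1]hept-2-en-2-olate | C=CC(C)(C)[C@@H]1[C@H]2C(O[Li])=CC(=C)[C@@H]1[C@]2(C#N)C | intermediate
12 | lithium (1R,5R,6R,7S)-6-[1-(lithioimino)ethyl]-6-methyl-4-methylidene-7-(2-methylbut-3-en-2-yl)bicyclo[3.1.1]hept-2-en-2-olate | C=CC(C)(C)[C@@H]1[C@H]2C(O[Li])=CC(=C)[C@@H]1[C@]2(C(C)=N[Li])C | intermediate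
13 | (1R,5R,6R,7S)-6-acetyl-4,6-dimethyl-7-(2-methylbut-3-en-2-yl)bicyclo[3.1.1]hept-3-en-2-one | C=CC(C)(C)[C@@H]1[C@H]2C(=O)C=C(C)[C@@H]1[C@]2(C(C)=O)C | intermediate
14 | 2-[(1R,5R,6R,7S)-6-acetyl-4,6-dimethyl-2-oxobicyclo[3.1.1]hept-3-en-7-yl]-2-methylpropanal | O=CC(C)(C)[C@@H]1[C@H]2C(=O)C=C(C)[C@@H]1[C@]2(C(C)=O)C | intermediate
15 | (1R,2R,7S,8R)-2,6,6,9-tetramethyltricyclo[5.4.0.0^{2,8}]undeca-4,9-diene-3,11-dione | O=C1C=CC(C)(C)[C@@H]2[C@H]3C(=O)C=C(C)[C@@H]2[C@]31C | intermediate
16 | (1R,2R,5R,7S,8R)-2,6,6,9-tetramethyl-5-(4,4,5,5-tetramethyl-1,3,2-dioxaborolan-2-yl)tricyclo[5.4.0.0^{2,8}]undec-9-ene-3,11-dione | O=C1C[C@@H](B2OC(C)(C)C(C)(C)O2)C(C)(C)[C@@H]3[C@H]4C(=O)C=C(C)[C@@H]3[C@]41C | intermediate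
17 | (1R,2R,5R,7S,8R)-5-hydroxy-2,6,6,9-tetramethyltricyclo[5.4.0.0^{2,8}]undec-9-ene-3,11-dione | O=C1C[C@@H](O)C(C)(C)[C@@H]2[C@H]3C(=O)C=C(C)[C@@H]2[C@]31C | intermediate
18 | (2E)-2-methylbut-2-enal (tiglic aldehyde) | C/C=C(\C)C=O | starting material
19 | (1R,2R,5R,7S,8R)-5-{[(2E)-1-hydroxy-2-methylbut-2-en-1-yl]oxy}-2,6,6,9-tetramethyltricyclo[5.4.0.0^{2,8}]undec-9-ene-3,11-dione (bound to trivalent samarium in the flask; hemiacetal carbon not defined) | O=C1C[C@@H](OC(O)/C(C)=C/C)C(C)(C)[C@@H]2[C@H]3C(=O)C=C(C)[C@@H]2[C@]31C | intermediate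
20 | (1R,2R,3R,5R,7S,8R)-3-hydroxy-2,6,6,9-tetramethyl-11-oxotricyclo[5.4.0.0^{2,8}]undec-9-en-5-yl (2E)-2-methylbut-2-enoate | O[C@@H]1C[C@@H](OC(=O)/C(C)=C/C)C(C)(C)[C@@H]2[C@H]3C(=O)C=C(C)[C@@H]2[C@]31C | intermediate
21 | (2Z)-2-methylbut-2-enoic acid (angelic acid) | C/C=C(/C)C(=O)O | starting material
22 | (1R,2R,3R,5R,7S,8R)-2,6,6,9-tetramethyl-3-{[(2Z)-2-methylbut-2-enoyl]oxy}-11-oxotricyclo[5.4.0.0^{2,8}]undec-9-en-5-yl (2E)-2-methylbut-2-enoate | C/C=C(/C)C(=O)O[C@@H]1C[C@@H](OC(=O)/C(C)=C/C)C(C)(C)[C@@H]2[C@H]3C(=O)C=C(C)[C@@H]2[C@]31C | target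

**Totals**
Total steps: 10. Longest linear sequence: 10 steps (1 to 22).

**Steps most likely to fail**

Step 2. The risk is the configuration at C5, which is set by protonation and is fixed once the hydrazone is made; only the drawn epimer can place the tert-alkyl group exo in step 4. Fallback (thermodynamic epimerisation and recycling instead of kinetic protonation control): the fallback sets out from 3 and 4. Run the addition with the same cinchona base and accept both C5 epimers, 5 and (2S,3S,4S)-2,3-diacetyl-4-formyl-2,5,5-trimethylhept-6-enenitrile F1. Separate them by chromatography and return F1 to the cinchona base at rt, where C5 (α to the formyl group) epimerises through the enol while the quaternary C11 is untouched. The fallback comes back at 5.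

Step 4 (the proposed new step). The risks are loss of the diazoalkane by carbene 1,2-hydrogen shift, and an exo diazonium group, which would send the vinyl carbon C8 across to give a bicyclo[2.2.1] ketone. Fallback (known chemistry: reductive carbonyl coupling, then a base-induced semipinacol shift): the fallback sets out from 7. Hydrazone exchange (acetone, BF3·OEt2 cat., rt) frees the aldehyde (1S,2R)-2-[(2R)-3,3-dimethyl-1-oxopent-4-en-2-yl]-1,3-dimethyl-5-oxocyclopent-3-ene-1-carbonitrile F2. SmI2, t-BuOH, THF, −78 °C then adds the aldehyde ketyl to the ring carbonyl, the new oxygen going trans to the exo tert-alkyl group, to give 1,6-endo-dihydroxy-3,7-dimethyl-5-exo-(2-methylbut-3-en-2-yl)bicyclo[2.2.1]hept-2-ene-7-carbonitrile F3. MsCl, Et3N, CH2Cl2, 0 °C sulfonylates only the secondary hydroxyl to 7-cyano-1-hydroxy-3,7-dimethyl-5-exo-(2-methylbut-3-en-2-yl)bicyclo[2.2.1]hept-2-en-6-endo-yl methanesulfonate F4. KOtBu, THF, 0 °C then moves C11 (antiperiplanar to the endo sulfonate) from C7 to C6. The fallback comes back at 10.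

Step 5. The risk is slow addition of MeLi to a nitrile on a quaternary carbon that faces the tert-alkyl arm, and incomplete protection of the enone. Fallback (covalent masking of the enone by reduction instead of enolate protection): the fallback sets out from 10. NaBH4, CeCl3·7H2O, MeOH, −40 °C gives the allylic alcohol (1R,5R,6R,7S)-4-hydroxy-2,6-dimethyl-7-(2-methylbut-3-en-2-yl)bicyclo[3.1.1]hept-2-ene-6-carbonitrile F5 (carbinol centre not defined; it is removed again). MeLi (4 equiv), THF, 0 °C to rt, then aqueous NH4Cl with SiO2, gives 1-[(1R,5R,6R,7S)-4-hydroxy-2,6-dimethyl-7-(2-methylbut-3-en-2-yl)bicyclo[3.1.1]hept-2-en-6-yl]ethan-1-one F6. MnO2, CH2Cl2, rt reoxidises the allylic alcohol. The fallback comes back at 13.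

**Further compounds**
F1 | step 2 | (2S,3S,4S)-2,3-diacetyl-4-formyl-2,5,5-trimethylhept-6-enenitrile | C=CC(C)(C)[C@@H](C=O)[C@H](C(C)=O)[C@](C#N)(C)C(C)=O
F2 | step 4 | (1S,2R)-2-[(2R)-3,3-dimethyl-1-oxopent-4-en-2-yl]-1,3-dimethyl-5-oxocyclopent-3-ene-1-carbonitrile | C=CC(C)(C)[C@H](C=O)[C@@H]1C(C)=CC(=O)[C@@]1(C#N)C
F3 | step 4 | 1,6-endo-dihydroxy-3,7-dimethyl-5-exo-(2-methylbut-3-en-2-yl)bicyclo[2.2.1]hept-2-ene-7-carbonitrile (cyano group syn to the C5–C6 bridge) | C=CC(C)(C)[C@@H]1[C@@H](O)[C@@]2(O)C=C(C)[C@@H]1[C@]2(C#N)C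
F4 | step 4 | 7-cyano-1-hydroxy-3,7-dimethyl-5-exo-(2-methylbut-3-en-2-yl)bicyclo[2.2.1]hept-2-en-6-endo-yl methanesulfonate | C=CC(C)(C)[C@@H]1[C@@H](OS(C)(=O)=O)[C@@]2(O)C=C(C)[C@@H]1[C@]2(C#N)C
F5 | step 5 | (1R,5R,6R,7S)-4-hydroxy-2,6-dimethyl-7-(2-methylbut-3-en-2-yl)bicyclo[3.1.1]hept-2-ene-6-carbonitrile | C=CC(C)(C)[C@@H]1[C@H]2C(O)C=C(C)[C@@H]1[C@]2(C#N)C
F6 | step 5 | 1-[(1R,5R,6R,7S)-4-hydroxy-2,6-dimethyl-7-(2-methylbut-3-en-2-yl)bicyclo[3.1.1]hept-2-en-6-yl]ethan-1-one | C=CC(C)(C)[C@@H]1[C@H]2C(O)C=C(C)[C@@H]1[C@]2(C(C)=O)C
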